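**Plan**

1. Numbering: C1 is the quaternary carbinol carrying C7H2OH, C2 is CHOH, C3 is CHOBz, C4=C5 is the alkene, C6 is CHOBz. TBS = tert-butyldimethylsilyl.
2. Retrosynthesis cuts the two benzoate C–O bonds, then the C3–O and C6–O bonds together (a 1,4-dioxygen bridge across a C3=C4–C5=C6 diene). The diene goes back to a C4 ketone, the C2–O bond is cut as a retro-oxa-Michael step, and the C1–O bond leads back to the arene of 4-hydroxybenzyl alcohol.
3. Enabling feature: C1 is the carbinol carbon of a prochiral p-quinol whose enone arms are C2=C3 and C6=C5, and O2 is cis to C7, so a boron atom bound to the C7 oxygen can deliver O2.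
4. Forward: dearomatisation gives the carbocycle. The only ring closed is the dioxaborinane C1–C7–O–B–O–C2 of the key step, later exchanged for an acetonide. The ketone becomes a dienyl triflate and then the diene; singlet oxygen and thiourea install O3 and O6; benzoylation and acetal hydrolysis finish.
5. Stereochemistry: C1 and C2 come from catalyst-controlled choice of one enantiotopic arm together with the tether (O2 cis to C7). C3 and C6 come from suprafacial addition of singlet oxygen to the diene face that carries the free C1 hydroxyl and is remote from the fused dioxane.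

Key step: step 5

Assumption: the sense of arm selection by a cinchona thiourea cannot be derived with confidence for a cross-conjugated dienone. The choice between the pseudo-enantiomeric quinine- and quinidine-derived catalysts is fixed in a first screen, and the route is written for whichever delivers 11.

**Route**

Step 1
Reactants: 1 4-hydroxybenzyl alcohol; 2 tert-butyldimethylsilyl chloride
Product: 3 4-{[(tert-butyldimethylsilyl)oxy]methyl}phenol
Conditions: imidazole, DMF, 0 °C
Reagents that add atoms: tert-butyldimethylsilyl chloride (2), CC(C)(C)[Si](C)(C)Cl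
Why: Imidazole-promoted silylation with one equivalent of the silyl chloride should take the unhindered, more nucleophilic benzylic hydroxyl in preference to the phenol, the usual chemoselective silyl ether formation on this diol.

Step 2
Reactants: 3 4-{[(tert-butyldimethylsilyl)oxy]methyl}phenol; 4 water
Product: 5 4-{[(tert-butyldimethylsilyl)oxy]methyl}-4-hydroxycyclohexa-2,5-dien-1-one
Conditions: PhI(OAc)2, MeCN/H2O (4:1), 0 °C
Reagents that add atoms: water (4), O
Why: This is the oxidative dearomatisation of a para-alkylphenol by trivalent iodine, in which the phenol exchanges onto PhI(OAc)2, iodobenzene departs and water captures the para carbon to give the p-quinol, while the silyl ether guards against the side-chain loss that a free hydroxymethyl group would risk.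

Step 3
Reactants: 5 4-{[(tert-butyldimethylsilyl)oxy]methyl}-4-hydroxycyclohexa-2,5-dien-1-one; 6 tert-butyldimethylsilyl trifluoromethanesulfonate
Product: 7 4-[(tert-butyldimethylsilyl)oxy]-4-{[(tert-butyldimethylsilyl)oxy]methyl}cyclohexa-2,5-dien-1-one
Conditions: 2,6-lutidine, CH2Cl2, 0 °C
Reagents that add atoms: tert-butyldimethylsilyl trifluoromethanesulfonate (6), CC(C)(C)[Si](C)(C)OS(=O)(=O)C(F)(F)F
Why: A silyl triflate with a hindered pyridine base is the standard silylation of a tertiary alcohol, and the cross-conjugated dienone, having no enolisable hydrogen, should be inert to it.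

Step 4
Reactants: 7 4-[(tert-butyldimethylsilyl)oxy]-4-{[(tert-butyldimethylsilyl)oxy]methyl}cyclohexa-2,5-dien-1-one
Product: 8 4-[(tert-butyldimethylsilyl)oxy]-4-(hydroxymethyl)cyclohexa-2,5-dien-1-one
Conditions: HF·pyridine, pyridine, THF, 0 °C
Reagents that add atoms: none
Why: Buffered HF·pyridine should cleave the primary silyl ether well before the tertiary one on the quaternary carbon (selective desilylation by steric differentiation), and acidic fluoride avoids the alkoxide that could trigger 1,4-silyl migration or loss of formaldehyde from the quinol.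

Step 5
Reactants: 8 4-[(tert-butyldimethylsilyl)oxy]-4-(hydroxymethyl)cyclohexa-2,5-dien-1-one; 9 phenylboronic acid
Product: 11 (4aR,8aS)-4a-[(tert-butyldimethylsilyl)oxy]-2-phenyl-4a,8a-dihydro-4H-1,3,2-benzodioxaborinin-7(8H)-one (cis-fused cyclic phenylboronate of O2 and O7; plan numbering 1R,2S), via boronic acid hemiester 10 (not isolated)
Conditions: 1-[3,5-bis(trifluoromethyl)phenyl]-3-(6'-methoxycinchonan-9-yl)thiourea (10 mol %; 9-epi-quinine or 9-epi-quinidine series, selected for the drawn configuration of 11), 4 Å molecular sieves, toluene, 25 °C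
Reagents that add atoms: phenylboronic acid (9), OB(O)c1ccccc1
Why: Proposed new method: phenylboronic acid esterifies the primary hydroxyl to give hemiester 10, whose remaining B–OH is activated by the quinuclidine nitrogen of the catalyst while the thiourea hydrogen-bonds the dienone carbonyl, so that the boron-bound oxygen adds to C2 of one enone arm and the resulting enol is protonated at C3; the closest known reactions are the amine–thiourea-catalysed intramolecular oxa-Michael addition of boronic acid hemiesters of γ- and δ-hydroxy enones and the organocatalytic oxa-Michael desymmetrisation of 4,4-disubstituted cyclohexadienones. The 1,3,2-dioxaborinane closes in a 6-exo-trig mode through a chair-like transition state. The configuration at C2 relative to C1 is fixed by the tether, which can deliver oxygen only to the face carrying C7 (cis ring fusion, O2 trans to the C1 oxygen), and the absolute configuration at C1 and C2 is fixed by the catalyst, which selects one of the two enantiotopic arms. The step needs enantiotopic-group selectivity, which rests on the chiral pocket of the bifunctional catalyst, and site selectivity for delivery from C7 rather than from the C1 oxygen, which the tertiary silyl ether secures by leaving only one hydroxyl able to bind boron. A second addition cannot follow because the single tether is consumed in the first ring closure.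

Step 6
Reactants: 11 (4aR,8aS)-4a-[(tert-butyldimethylsilyl)oxy]-2-phenyl-4a,8a-dihydro-4H-1,3,2-benzodioxaborinin-7(8H)-one; 12 2,2-dimethoxypropane
Product: 14 (4aR,8aS)-4a-[(tert-butyldimethylsilyl)oxy]-2,2-dimethyl-4a,8a-dihydro-4H-1,3-benzodioxin-7(8H)-one, via keto diol 13 (not isolated)
Conditions: 30% aq. H2O2, pH 7 phosphate buffer, THF, 0 °C; then 12, pyridinium p-toluenesulfonate, acetone, 25 °C
Reagents that add atoms: 2,2-dimethoxypropane (12), COC(C)(C)OC
Why: Oxidative cleavage of the B–phenyl bond by hydrogen peroxide at neutral pH (boronate oxidation) should release the C2/C7 diol without epoxidising the enone, and acid-catalysed transketalisation then closes the six-membered isopropylidene acetal on the only two free hydroxyls, neither operation touching C1 or C2.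

Step 7
Reactants: 14 (4aR,8aS)-4a-[(tert-butyldimethylsilyl)oxy]-2,2-dimethyl-4a,8a-dihydro-4H-1,3-benzodioxin-7(8H)-one; 15 N-(5-chloropyridin-2-yl)-1,1,1-trifluoro-N-[(trifluoromethyl)sulfonyl]methanesulfonamide
Product: 16 (4aR,8aS)-4a-[(tert-butyldimethylsilyl)oxy]-2,2-dimethyl-4a,8a-dihydro-4H-1,3-benzodioxin-7-yl trifluoromethanesulfonate (C3=C4(OTf)–C5=C6 dienyl triflate)
Conditions: LiN(SiMe3)2, THF, −78 °C; then 15, −78 °C
Reagents that add atoms: N-(5-chloropyridin-2-yl)-1,1,1-trifluoro-N-[(trifluoromethyl)sulfonyl]methanesulfonamide (15), Clc1ccc(nc1)N(S(=O)(=O)C(F)(F)F)S(=O)(=O)C(F)(F)F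
Why: Kinetic deprotonation can occur only at C3 because C1 is quaternary, and O-sulfonylation of the cross-conjugated lithium dienolate by the N-pyridyl triflimide at −78 °C (enol triflate formation) should outrun β-elimination of the C2 oxygen.

Step 8
Reactants: 16 (4aR,8aS)-4a-[(tert-butyldimethylsilyl)oxy]-2,2-dimethyl-4a,8a-dihydro-4H-1,3-benzodioxin-7-yl trifluoromethanesulfonate
Product: 17 tert-butyl{[(4aR,8aS)-2,2-dimethyl-4H-1,3-benzodioxin-4a(8aH)-yl]oxy}dimethylsilane (C3=C4–C5=C6 diene)
Conditions: Pd(OAc)2 (cat.), PPh3, HCO2H, Bu3N, DMF, 40 °C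
Reagents that add atoms: none
Why: Palladium-catalysed formate hydrogenolysis of an enol triflate (oxidative addition to zerovalent palladium, formate exchange, loss of CO2, C–H reductive elimination) should replace the triflate by hydrogen and leave the diene and both stereocentres intact.

Step 9
Reactants: 17 tert-butyl{[(4aR,8aS)-2,2-dimethyl-4H-1,3-benzodioxin-4a(8aH)-yl]oxy}dimethylsilane
Product: 18 (4aR,8aS)-2,2-dimethyl-4H-1,3-benzodioxin-4a(8aH)-ol
Conditions: Bu4NF, THF, 0 to 25 °C
Reagents that add atoms: none
Why: Fluoride-induced desilylation frees the tertiary hydroxyl at a stage where no enolisable carbonyl or β-alkoxy ketone remains, and the basic medium avoids the acid-triggered dehydrative aromatisation to which this dienol is prone.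

Step 10
Reactants: 18 (4aR,8aS)-2,2-dimethyl-4H-1,3-benzodioxin-4a(8aH)-ol; 19 oxygen
Product: 21 (4aS,5S,8R,8aS)-2,2-dimethyl-4a,5,8,8a-tetrahydro-4H-1,3-benzodioxine-4a,5,8-triol (O3 and O6 cis to each other and to the C1 hydroxyl, trans to O2), via endoperoxide 20 (not isolated)
Conditions: O2, 5,10,15,20-tetraphenylporphyrin (cat.), visible light, CH2Cl2, −30 °C; then thiourea, MeOH, 25 °C
Reagents that add atoms: oxygen (19), O=O
Why: Singlet-oxygen [4+2] cycloaddition to a cyclohexa-1,3-diene followed by thiourea reduction of the O–O bond is the established route to cis-1,4-diols of cyclohexenes, and the oxygen should add suprafacially to the face that carries the hydrogen-bonding C1 hydroxyl and lies opposite the fused dioxane ring and the C2 oxygen, which sets C3 and C6 together.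

Step 11
Reactants: 21 (4aS,5S,8R,8aS)-2,2-dimethyl-4a,5,8,8a-tetrahydro-4H-1,3-benzodioxine-4a,5,8-triol; 22 benzoyl chloride
Product: 23 (4aS,5S,8R,8aS)-4a-hydroxy-2,2-dimethyl-4a,5,8,8a-tetrahydro-4H-1,3-benzodioxine-5,8-diyl dibenzoate
Conditions: pyridine, 4-(dimethylamino)pyridine (cat.), CH2Cl2, 0 to 25 °C
Reagents that add atoms: benzoyl chloride (22), O=C(Cl)c1ccccc1
Why: Acylation under nucleophilic catalysis should esterify the two secondary allylic hydroxyls, whereas the tertiary C1 hydroxyl is too hindered to react under these conditions.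

Step 12
Reactants: 23 (4aS,5S,8R,8aS)-4a-hydroxy-2,2-dimethyl-4a,5,8,8a-tetrahydro-4H-1,3-benzodioxine-5,8-diyl dibenzoate
Product: 24 (1R,2S,3R,6S)-1,2-dihydroxy-1-(hydroxymethyl)cyclohex-4-ene-3,6-diyl dibenzoate (plan numbering; the target)
Conditions: AcOH/H2O (4:1), 40 °C
Reagents that add atoms: none
Why: Mild aqueous acid hydrolyses the isopropylidene acetal (acetal hydrolysis) while the benzoates and the allylic C–O bonds should survive, and acidic rather than basic conditions keep the benzoyl groups from migrating to the freed hydroxyls.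

**Compound list**

1 | 4-hydroxybenzyl alcohol | OCc1ccc(O)cc1 | starting material
2 | tert-butyldimethylsilyl chloride | CC(C)(C)[Si](C)(C)Cl | starting material
3 | 4-{[(tert-butyldimethylsilyl)oxy]methyl}phenol | CC(C)(C)[Si](C)(C)OCc1ccc(O)cc1 | intermediate
4 | water | O | starting material
5 | 4-{[(tert-butyldimethylsilyl)oxy]methyl}-4-hydroxycyclohexa-2,5-dien-1-one | O=C1C=CC(O)(CO[Si](C)(C)C(C)(C)C)C=C1 | intermediate
6 | tert-butyldimethylsilyl trifluoromethanesulfonate | CC(C)(C)[Si](C)(C)OS(=O)(=O)C(F)(F)F | starting material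
7 | 4-[(tert-butyldimethylsilyl)oxy]-4-{[(tert-butyldimethylsilyl)oxy]methyl}cyclohexa-2,5-dien-1-one | O=C1C=CC(O[Si](C)(C)C(C)(C)C)(CO[Si](C)(C)C(C)(C)C)C=C1 | intermediate
8 | 4-[(tert-butyldimethylsilyl)oxy]-4-(hydroxymethyl)cyclohexa-2,5-dien-1-one (prochiral p-quinol) | O=C1C=CC(O[Si](C)(C)C(C)(C)C)(CO)C=C1 | intermediate
9 | phenylboronic acid | OB(O)c1ccccc1 | starting material
10 | {1-[(tert-butyldimethylsilyl)oxy]-4-oxocyclohexa-2,5-dien-1-yl}methyl hydrogen phenylboronate (hemiester) | O=C1C=CC(O[Si](C)(C)C(C)(C)C)(COB(O)c2ccccc2)C=C1 | intermediate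
11 | (4aR,8aS)-4a-[(tert-butyldimethylsilyl)oxy]-2-phenyl-4a,8a-dihydro-4H-1,3,2-benzodioxaborinin-7(8H)-one | O=C1C=C[C@@]2(O[Si](C)(C)C(C)(C)C)COB(c3ccccc3)O[C@H]2C1 | intermediate
12 | 2,2-dimethoxypropane | COC(C)(C)OC | starting material
13 | (4R,5S)-4-[(tert-butyldimethylsilyl)oxy]-5-hydroxy-4-(hydroxymethyl)cyclohex-2-en-1-one | O=C1C=C[C@@](O[Si](C)(C)C(C)(C)C)(CO)[C@@H](O)C1 | intermediate
14 | (4aR,8aS)-4a-[(tert-butyldimethylsilyl)oxy]-2,2-dimethyl-4a,8a-dihydro-4H-1,3-benzodioxin-7(8H)-one | O=C1C=C[C@@]2(O[Si](C)(C)C(C)(C)C)COC(C)(C)O[C@H]2C1 | intermediate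
15 | N-(5-chloropyridin-2-yl)-1,1,1-trifluoro-N-[(trifluoromethyl)sulfonyl]methanesulfonamide | Clc1ccc(nc1)N(S(=O)(=O)C(F)(F)F)S(=O)(=O)C(F)(F)F | starting material
16 | (4aR,8aS)-4a-[(tert-butyldimethylsilyl)oxy]-2,2-dimethyl-4a,8a-dihydro-4H-1,3-benzodioxin-7-yl trifluoromethanesulfonate | O=S(=O)(OC1=C[C@@H]2OC(C)(C)OC[C@]2(O[Si](C)(C)C(C)(C)C)C=C1)C(F)(F)F | intermediate
17 | tert-butyl{[(4aR,8aS)-2,2-dimethyl-4H-1,3-benzodioxin-4a(8aH)-yl]oxy}dimethylsilane | C1=C[C@@H]2OC(C)(C)OC[C@]2(O[Si](C)(C)C(C)(C)C)C=C1 | intermediate
18 | (4aR,8aS)-2,2-dimethyl-4H-1,3-benzodioxin-4a(8aH)-ol | C1=C[C@@H]2OC(C)(C)OC[C@]2(O)C=C1 | intermediate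
19 | oxygen | O=O | starting material
20 | endoperoxide: C3,C6-epidioxy bridge (2,3-dioxabicyclo[2.2.2]oct-5-ene core) on the face of the C1 hydroxyl, C2/C7 isopropylidene acetal retained; plan numbering 1R,2S,3R,6S | O[C@]12COC(C)(C)O[C@H]1[C@H]3C=C[C@@H]2OO3 | intermediate
21 | (4aS,5S,8R,8aS)-2,2-dimethyl-4a,5,8,8a-tetrahydro-4H-1,3-benzodioxine-4a,5,8-triol | O[C@]12COC(C)(C)O[C@H]1[C@H](O)C=C[C@@H]2O | intermediate
22 | benzoyl chloride | O=C(Cl)c1ccccc1 | starting material
23 | (4aS,5S,8R,8aS)-4a-hydroxy-2,2-dimethyl-4a,5,8,8a-tetrahydro-4H-1,3-benzodioxine-5,8-diyl dibenzoate | O[C@]12COC(C)(C)O[C@H]1[C@H](OC(=O)c3ccccc3)C=C[C@@H]2OC(=O)c4ccccc4 | intermediate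
24 | (1R,2S,3R,6S)-1,2-dihydroxy-1-(hydroxymethyl)cyclohex-4-ene-3,6-diyl dibenzoate (plan numbering) | O=C(O[C@H]1C=C[C@@H](OC(=O)c2ccccc2)[C@H](O)[C@]1(O)CO)c1ccccc1 | target

**Step count and risks**

Total: 12 steps. Longest linear sequence: 12 steps (1 to 24).

Steps most likely to fail:

1. Step 5 (the new method). The catalyst may discriminate poorly between the two enone arms, or the hemiester may add sluggishly to the hindered cross-conjugated dienone, so that the boronate forms slowly or in low enantiomeric purity. The fallback sets out from 8 and uses the chiral phosphoric acid-catalysed acetalisation/oxa-Michael cascade known for desymmetrising p-quinols and p-peroxyquinols with aldehydes. With isobutyraldehyde and 3,3'-bis(2,4,6-triisopropylphenyl)-1,1'-binaphthyl-2,2'-diyl hydrogen phosphate (the enantiomer with the required sense of induction) in 1,2-dichloroethane, the hemiacetal oxygen should add to C2 and give the cis-fused isobutylidene acetal F1. Hydrolysis of this acetal in aqueous AcOH/THF comes back to the route at keto diol 13, which enters the second operation of step 6.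

2. Step 10. Singlet oxygen may add with poor facial selectivity, and an ene reaction at the C2 hydrogen or aromatisation of the dienol may compete. The fallback sets out from 14 and installs O3 and O6 one at a time.
   - HF·pyridine in THF removes the silyl group to give the hydroxy enone F2.
   - tBuOOH with catalytic benzyltrimethylammonium hydroxide in THF at 0 °C should give the epoxy ketone F3, by hydroxyl-directed Weitz–Scheffer epoxidation on the face of the C1 hydroxyl.
   - Me3SiOTf and Et3N convert it into the trimethylsilyl enol ether F4, in which the C1 hydroxyl is also silylated.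
   - Dimethyldioxirane followed by citric acid in MeOH should give the C3-hydroxy ketone F5, by Rubottom oxidation anti to the C2 oxygen.
   - N2H4·H2O with catalytic AcOH in MeOH (Wharton transposition) moves the oxygen to C6 and the alkene to C4=C5, coming back to the route at 21.

3. Step 7. The lithium enolate at C3 may expel the C2 oxygen (β-elimination, the reverse of the oxa-Michael step) before it is trapped. The fallback sets out from 14 and avoids any enolate. Luche reduction (NaBH4, CeCl3·7H2O, MeOH, −78 °C) gives the allylic alcohol F6, and ClCO2Me with pyridine gives the allylic methyl carbonate F7. Pd(PPh3)4 with Et3N in THF at 65 °C should then ionise the carbonate to a π-allylpalladium species that loses a β-hydrogen from C3, the only carbon that carries one (palladium-catalysed 1,4-elimination of an allylic carbonate), coming back to the route at diene 17.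

**Further compounds**

F1 | step 5 | (4aR,8aS)-4a-[(tert-butyldimethylsilyl)oxy]-2-(propan-2-yl)-4a,8a-dihydro-4H-1,3-benzodioxin-7(8H)-one (acetal carbon: either epimer, removed on hydrolysis) | O=C1C=C[C@@]2(O[Si](C)(C)C(C)(C)C)COC(C(C)C)O[C@H]2C1
F2 | step 10 | (4aR,8aS)-4a-hydroxy-2,2-dimethyl-4a,8a-dihydro-4H-1,3-benzodioxin-7(8H)-one | O=C1C=C[C@@]2(O)COC(C)(C)O[C@H]2C1
F3 | step 10 | C5,C6-epoxy ketone of F2, epoxide on the face of the C1 hydroxyl (plan numbering) | O=C1C[C@@H]2OC(C)(C)OC[C@]2(O)[C@H]3O[C@H]31
F4 | step 10 | C3=C4 trimethylsilyl enol ether of F3 with the C1 hydroxyl as trimethylsilyl ether | C[Si](C)(C)OC1=C[C@@H]2OC(C)(C)OC[C@]2(O[Si](C)(C)C)[C@H]3O[C@H]31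
F5 | step 10 | C3-hydroxy derivative of F3, hydroxyl trans to the C2 oxygen | O=C1[C@@H](O)[C@@H]2OC(C)(C)OC[C@]2(O)[C@H]3O[C@H]31
F6 | step 7 | (4aR,8aS)-4a-[(tert-butyldimethylsilyl)oxy]-2,2-dimethyl-4a,7,8,8a-tetrahydro-4H-1,3-benzodioxin-7-ol (carbinol carbon: either epimer, lost on elimination) | OC1C=C[C@@]2(O[Si](C)(C)C(C)(C)C)COC(C)(C)O[C@H]2C1
F7 | step 7 | methyl carbonate of F6 | COC(=O)OC1C=C[C@@]2(O[Si](C)(C)C(C)(C)C)COC(C)(C)O[C@H]2C1
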